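Everything rests on cutting C18–C19 of the central six-membered carbocycle (C2, C16, C17, C20, C19, C18). That ring alone connects the N1/C2/C7 indoline to the N4/C20/C15 pyrrolidinol, and C18 and C19 are plain methylenes flanked by the aminated quaternary carbons C2 and C20, so each is masked as a vinyl group. After an aldol has joined the halves at C16–C17, one ring-closing metathesis makes C18=C19 and the carbocycle. The metathesis substrate is the bis-vinyl 1,7-diene still carrying the aldol hydroxyl at C17, which is eliminated once the ring enforces a cis alkene.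

Key step: step 17

Remarks
- Atom labels are the biogenetic ones of the target; C21 and C22 are the ester carbons on C7 and C16.
- For step 1, the pseudoenantiomer of the cinchona catalyst that delivers (S)-3 is meant.
- Compounds 9 and 14 (one extra centre each) and 36–38 (C16, C17) are diastereomer mixtures whose extra centres are erased later; their SMILES leave these centres open.

Indoline half (steps 1–7)

Step 1
Reactants: 1 methyl 2-oxoindoline-3-carboxylate; 2 methyl vinyl ketone
Product: 3 methyl (3S)-2-oxo-3-(3-oxobutyl)indoline-3-carboxylate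
Conditions: 9-amino-9-deoxy-epi-quinine or -epi-quinidine 3,5-bis(trifluoromethyl)phenylthiourea (10 mol%; the series that gives the (3S) product), PhMe, −20 °C
Reagents that add atoms: methyl vinyl ketone, CC(=O)C=C
Why: Cinchona-base/thiourea catalysed Michael addition of the enolised β-amido ester to the enone is a standard way to quaternise C3 of an oxindole, the catalyst holding enol and ketone in a chiral pocket so that the enone is taken up on one face of C7 and the (S) centre of the target is set here.

Step 2
Reactants: 3 methyl (3S)-2-oxo-3-(3-oxobutyl)indoline-3-carboxylate; 4 methyl chloroformate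
Product: 5 dimethyl (3S)-2-oxo-3-(3-oxobutyl)indoline-1,3-dicarboxylate
Conditions: ClCO2Me, Et3N, DMAP (cat.), CH2Cl2, 0 °C
Reagents that add atoms: methyl chloroformate, COC(=O)Cl
Why: DMAP-catalysed N-acylation of the lactam nitrogen, which installs the final N1 carbamate and turns the lactam carbonyl into an imide-type electrophile for step 4.

Step 3
Reactants: 5 dimethyl (3S)-2-oxo-3-(3-oxobutyl)indoline-1,3-dicarboxylate; 6 tert-butyldimethylsilyl trifluoromethanesulfonate
Product: 7 dimethyl (3S)-3-[3-(tert-butyldimethylsilyloxy)but-3-en-1-yl]-2-oxoindoline-1,3-dicarboxylate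
Conditions: TBSOTf, Et3N, CH2Cl2, −78 → 0 °C
Reagents that add atoms: tert-butyldimethylsilyl trifluoromethanesulfonate, CC(C)(C)[Si](C)(C)OS(=O)(=O)C(F)(F)F
Why: Soft enolisation with a silyl triflate and an amine silylates the methyl ketone on its less substituted side, which masks the ketone towards the Grignard reagent and makes C16 the only nucleophilic carbon in step 5.

Step 4
Reactants: 7 dimethyl (3S)-3-[3-(tert-butyldimethylsilyloxy)but-3-en-1-yl]-2-oxoindoline-1,3-dicarboxylate; 8 vinylmagnesium bromide
Product: 9 dimethyl (3S)-3-[3-(tert-butyldimethylsilyloxy)but-3-en-1-yl]-2-hydroxy-2-vinylindoline-1,3-dicarboxylate (both C2 epimers)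
Conditions: CH2=CHMgBr (1.2 equiv), THF, −78 °C; aq NH4Cl
Reagents that add atoms: vinylmagnesium bromide, C=C[Mg]Br
Why: Grignard addition to an N-acyl lactam, whose imide-type carbonyl (chelated with the C7 ester) is the most electrophilic site at −78 °C, gives the N-acyl hemiaminal that the adjacent quaternary carbon keeps cyclic, and its C2 configuration is of no account because C2 becomes planar in step 5.

Step 5
Reactants: 9 dimethyl (3S)-3-[3-(tert-butyldimethylsilyloxy)but-3-en-1-yl]-2-hydroxy-2-vinylindoline-1,3-dicarboxylate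
Product: 11 dimethyl (4aS,9aS)-2-oxo-9a-vinyl-1,2,3,4-tetrahydro-4aH-carbazole-4a,9(9aH)-dicarboxylate, via N-acyliminium ion 10 (not isolated)
Conditions: TMSOTf (20 mol%), CH2Cl2, −78 → 0 °C
Reagents that add atoms: none
Why: N-acyliminium ion cyclisation of Mukaiyama–Mannich type, in which the silyl triflate ionises the hemiaminal and the tethered silyl enol ether attacks C2 through a six-membered chair that is only possible on the face carrying its own chain, so the new ring is cis-fused and C2 is set with C16 cis to C6 and the vinyl group cis to the C7 ester.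

Step 6
Reactants: 11 dimethyl (4aS,9aS)-2-oxo-9a-vinyl-1,2,3,4-tetrahydro-4aH-carbazole-4a,9(9aH)-dicarboxylate; 12 3-phenyl-2-(phenylsulfonyl)oxaziridine
Product: 14 dimethyl (4aS,9aS)-3-hydroxy-2-oxo-9a-vinyl-1,2,3,4-tetrahydro-4aH-carbazole-4a,9(9aH)-dicarboxylate (both C3 epimers; carbazole C3 is C5), via sodium enolate 13 (not isolated)
Conditions: NaN(SiMe3)2, THF, −78 °C; then 12, −78 °C; AcOH
Reagents that add atoms: 3-phenyl-2-(phenylsulfonyl)oxaziridine, O=S(=O)(c1ccccc1)N1OC1c1ccccc1
Why: Kinetic deprotonation takes the C5 methylene, which unlike C16 is not flanked by a quaternary carbon, and the Davis oxaziridine hydroxylates that enolate (α-hydroxylation of a ketone enolate), the new carbinol configuration being erased in step 7.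

Step 7
Reactants: 14 dimethyl (4aS,9aS)-3-hydroxy-2-oxo-9a-vinyl-1,2,3,4-tetrahydro-4aH-carbazole-4a,9(9aH)-dicarboxylate; 15 methanol; 16 trimethyl orthoformate
Product: 18 dimethyl (2S,3S)-3-(2,2-dimethoxyethyl)-2-(2-methoxy-2-oxoethyl)-2-vinylindoline-1,3-dicarboxylate, via aldehyde diester 17 (not isolated)
Conditions: Pb(OAc)4, MeOH/PhMe, 0 °C; then HC(OMe)3, p-TsOH (cat.), rt
Reagents that add atoms: methanol, CO; trimethyl orthoformate, COC(OC)OC
Why: Criegee-type glycol cleavage of the α-ketol (as its methanol hemiketal) by Pb(OAc)4 breaks C5–C22 to give the C16 methyl ester and the C5 aldehyde in one stroke without touching the vinyl group, and acid-catalysed acetalisation in the same methanolic medium protects the aldehyde for the enolate chemistry of step 16.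

Pyrrolidine half (steps 8–15)

Step 8
Reactants: 19 cis-3-hydroxy-L-proline; 20 di-tert-butyl dicarbonate
Product: 21 (2S,3R)-1-(tert-butoxycarbonyl)-3-hydroxypyrrolidine-2-carboxylic acid
Conditions: Boc2O, NaOH, dioxane/H2O, 0 °C → rt; HCl to pH 3
Reagents that add atoms: di-tert-butyl dicarbonate, CC(C)(C)OC(=O)OC(=O)OC(C)(C)C
Why: Schotten–Baumann carbamoylation of the secondary amine with Boc2O, which touches neither stereocentre.

Step 9
Reactants: 21 (2S,3R)-1-(tert-butoxycarbonyl)-3-hydroxypyrrolidine-2-carboxylic acid; 22 pivalaldehyde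
Product: 24 tert-butyl 2-tert-butyl-4-oxohexahydro-[1,3]dioxino[5,4-b]pyrrole-5-carboxylate (cis-fused dioxanone; acetal and ring-fusion hydrogens all cis), via bis(trimethylsilyl) derivative 23 (not isolated)
Conditions: TMSCl, Et3N, CH2Cl2, 0 °C → rt; then t-BuCHO, TMSOTf (5 mol%), CH2Cl2, −78 °C
Reagents that add atoms: pivalaldehyde, CC(C)(C)C=O
Why: Silyl-triflate-catalysed acetalisation of the bis-silylated β-hydroxy acid (Noyori conditions) gives the Seebach 1,3-dioxan-4-one, a ring that the cis acid closes readily and in which the tert-butyl group should take the equatorial position (this acetal centre is incidental).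

Step 10
Reactants: 24 tert-butyl 2-tert-butyl-4-oxohexahydro-[1,3]dioxino[5,4-b]pyrrole-5-carboxylate; 25 formaldehyde (monomer from cracked paraformaldehyde)
Product: 27 4a-(hydroxymethyl) derivative of 24 (hydroxymethyl on the face of the former C20 hydrogen), via lithium enolate 26 (not isolated)
Conditions: LiN(i-Pr)2, THF, −78 °C; then CH2O (gas), −78 °C; AcOH
Reagents that add atoms: formaldehyde, C=O
Why: Aldol reaction of the dioxanone lithium enolate with formaldehyde, in which the electrophile can only arrive on the convex face opposite the acetal bridge, which keeps the cis ring fusion and so places the new carbon (C19) trans to O15 and leaves the carboxyl carbon (C17) cis to it, setting the C20 quaternary centre.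

Step 11
Reactants: 27 4a-(hydroxymethyl) derivative of 24
Product: 28 4a-formyl derivative of 24
Conditions: Dess–Martin periodinane, CH2Cl2, rt
Reagents that add atoms: none
Why: Dess–Martin oxidation of a neopentyl primary alcohol under neutral conditions, the quaternary α-carbon excluding epimerisation or elimination.

Step 12
Reactants: 28 4a-formyl derivative of 24; 29 methyltriphenylphosphonium bromide
Product: 30 4a-vinyl derivative of 24
Conditions: Ph3PCH3Br, KN(SiMe3)2, THF, 0 °C; then 28, −78 → 0 °C
Reagents that add atoms: methyltriphenylphosphonium bromide, C[P+](c1ccccc1)(c1ccccc1)c1ccccc1.[Br-]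
Why: Wittig methylenation of a non-enolisable aldehyde at low temperature, which turns C19 into the vinyl group while the hindered lactone carbonyl is left alone.

Step 13
Reactants: 30 4a-vinyl derivative of 24; 15 methanol
Product: 31 1-tert-butyl 2-methyl (2S,3R)-3-hydroxy-2-vinylpyrrolidine-1,2-dicarboxylate
Conditions: K2CO3 (cat.), MeOH, 0 °C
Reagents that add atoms: methanol, CO
Why: Base-catalysed methanolysis (transesterification) of the acylal, an activated lactone, gives the methyl ester, and the hemiacetal so released collapses to pivalaldehyde and the free C15 hydroxyl without touching C20.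

Step 14
Reactants: 31 1-tert-butyl 2-methyl (2S,3R)-3-hydroxy-2-vinylpyrrolidine-1,2-dicarboxylate; 32 triethylsilyl trifluoromethanesulfonate
Product: 33 1-tert-butyl 2-methyl (2S,3R)-3-(triethylsilyloxy)-2-vinylpyrrolidine-1,2-dicarboxylate
Conditions: TESOTf, 2,6-lutidine, CH2Cl2, −78 → 0 °C
Reagents that add atoms: triethylsilyl trifluoromethanesulfonate, CC[Si](CC)(CC)OS(=O)(=O)C(F)(F)F
Why: Silylation of the hindered secondary alcohol with a silyl triflate and 2,6-lutidine, the triethylsilyl ether being chosen because it falls off together with Boc and the acetal in step 19.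

Step 15
Reactants: 33 1-tert-butyl 2-methyl (2S,3R)-3-(triethylsilyloxy)-2-vinylpyrrolidine-1,2-dicarboxylate
Product: 34 tert-butyl (2S,3R)-2-formyl-3-(triethylsilyloxy)-2-vinylpyrrolidine-1-carboxylate
Conditions: i-Bu2AlH, CH2Cl2, −78 °C; aq potassium sodium tartrate
Reagents that add atoms: none
Why: Partial reduction of the ester with i-Bu2AlH at −78 °C, where the tetrahedral aluminium alkoxide of an α-quaternary N-Boc amino ester is held by chelation until work-up and then gives the non-enolisable C17 aldehyde.

Union and completion (steps 16–20)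

Step 16
Reactants: 18 dimethyl (2S,3S)-3-(2,2-dimethoxyethyl)-2-(2-methoxy-2-oxoethyl)-2-vinylindoline-1,3-dicarboxylate; 34 tert-butyl (2S,3R)-2-formyl-3-(triethylsilyloxy)-2-vinylpyrrolidine-1-carboxylate
Product: 36 aldol adduct joining the halves through C16–C17 (C17 carbinol; bis-vinyl 1,7-diene; mixture at C16 and C17), via lithium ester enolate 35 (not isolated)
Conditions: LiN(i-Pr)2, THF, −78 °C; then 34, −78 °C; AcOH, −78 °C
Reagents that add atoms: none
Why: Lithium ester enolate aldol addition to a non-enolisable aldehyde at −78 °C forms the C16–C17 bond that joins the halves, the only acidic C–H of 18 being at C16, and no control of C16 or C17 is sought because C17 is eliminated in step 18 and C16 is reset in step 20.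

Step 17
Reactants: 36 aldol adduct joining the halves through C16–C17
Product: 37 cyclohexene carrying both spiro rings (C18=C19; C17 hydroxyl; C16 ester; N4-Boc; O15-TES; C5 dimethyl acetal)
Conditions: second-generation Grubbs catalyst RuCl2(=CHPh)(PCy3)(H2IMes) (5–10 mol%), PhMe (0.005 M), 80 °C
Reagents that add atoms: none
Why: The ruthenium benzylidene exchanges onto one of the two monosubstituted alkenes, the new alkylidene adds to the other vinyl group through a ruthenacyclobutane, and cycloreversion releases ethene and leaves the C18=C19 bond. This is ring-closing olefin metathesis of a 1,7-diene to a cyclohexene, established for dienes whose allylic carbons are fully substituted. The one ring closed is the six-membered carbocycle (C2, C16, C17, C20, C19, C18), formed by intramolecular [2+2] cycloaddition and cycloreversion along the C2–C16–C17–C20 tether, which can only give the cis ring alkene. No stereocentre is created, so C2, C7, C15 and C20 are carried through unchanged and the C16/C17 mixture from step 16 is irrelevant here. The selectivity required is cyclisation over intermolecular metathesis, and the substrate secures it because both vinyl groups sit on quaternary carbons (slow homodimerisation, gem-disubstitution favouring the folded chain) and because the C16–C17 link is still saturated and free to rotate. High dilution and loss of ethene complete the bias, and the free C17 hydroxyl, esters, carbamates, acetal and silyl ether are inert to the catalyst.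

Step 18
Reactants: 37 cyclohexene carrying both spiro rings
Product: 39 cyclohexa-1,4-diene ester (C16=C17 and C18=C19; N4-Boc; O15-TES; C5 dimethyl acetal), via C17 mesylate 38 (not isolated)
Conditions: MsCl, Et3N, CH2Cl2, 0 °C; then DBU, 0 °C → rt
Reagents that add atoms: none
Why: Mesylation followed by E1cB elimination through the ester enolate, in which C16–H is the only β-hydrogen and the ring forces the cis alkene, so that all aldol diastereomers converge on one cyclohexa-1,4-diene ester.

Step 19
Reactants: 39 cyclohexa-1,4-diene ester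
Product: 42 bridged diene (16,17,18,19-tetradehydro target; N4–C5 bond closed; free C15 hydroxyl), via amino aldehyde 40 (not isolated), via bridged iminium ion 41 (not isolated)
Conditions: CF3CO2H/CH2Cl2/H2O, 0 °C → rt; evaporate; then NaBH(OAc)3, ClCH2CH2Cl (0.005 M), rt; aq NaHCO3
Reagents that add atoms: none
Why: Aqueous CF3CO2H removes Boc, the triethylsilyl ether and the acetal, and N4 and the C5 aldehyde, held on the same face of the boat-shaped cyclohexadiene by the C2 and C20 configurations, condense to a bridged iminium ion that NaBH(OAc)3 reduces (intramolecular reductive amination), no stereocentre being formed.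

Step 20
Reactants: 42 bridged diene
Product: 43 CNP0144467.2 (target)
Conditions: H2 (1–4 atm), Pd/C, MeOH, AcOH (2 equiv), rt
Reagents that add atoms: none
Why: Heterogeneous hydrogenation (syn addition) saturates C18=C19 and the C16=C17 enoate, and hydrogen should reach C16 from the alkene face that looks at the two-carbon bridge, away from the N4–C5–C6–C7 bridge arching over the other face, which puts H16 towards C18–C19 and the ester towards the aza bridge as in the target, the amine being protonated so that it cannot anchor the catalyst.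

Compound list
1 | methyl 2-oxoindoline-3-carboxylate | COC(=O)C1C(=O)Nc2ccccc12 | starting material
2 | methyl vinyl ketone (but-3-en-2-one) | CC(=O)C=C | starting material
3 | methyl (3S)-2-oxo-3-(3-oxobutyl)indoline-3-carboxylate | O=C1Nc2ccccc2[C@@]1(C(=O)OC)CCC(C)=O | intermediate
4 | methyl chloroformate | COC(=O)Cl | starting material
5 | dimethyl (3S)-2-oxo-3-(3-oxobutyl)indoline-1,3-dicarboxylate | O=C1N(C(=O)OC)c2ccccc2[C@@]1(C(=O)OC)CCC(C)=O | intermediate
6 | tert-butyldimethylsilyl trifluoromethanesulfonate | CC(C)(C)[Si](C)(C)OS(=O)(=O)C(F)(F)F | starting material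
7 | dimethyl (3S)-3-[3-(tert-butyldimethylsilyloxy)but-3-en-1-yl]-2-oxoindoline-1,3-dicarboxylate | O=C1N(C(=O)OC)c2ccccc2[C@@]1(C(=O)OC)CCC(=C)O[Si](C)(C)C(C)(C)C | intermediate
8 | vinylmagnesium bromide | C=C[Mg]Br | starting material
9 | dimethyl (3S)-3-[3-(tert-butyldimethylsilyloxy)but-3-en-1-yl]-2-hydroxy-2-vinylindoline-1,3-dicarboxylate, both C2 epimers | C=CC1(O)N(C(=O)OC)c2ccccc2[C@@]1(C(=O)OC)CCC(=C)O[Si](C)(C)C(C)(C)C | intermediate
10 | 2-vinyl N-acyliminium ion from 9 (3H-indolium, N1-CO2Me) | C=CC1=[N+](C(=O)OC)c2ccccc2[C@@]1(C(=O)OC)CCC(=C)O[Si](C)(C)C(C)(C)C | intermediate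
11 | dimethyl (4aS,9aS)-2-oxo-9a-vinyl-1,2,3,4-tetrahydro-4aH-carbazole-4a,9(9aH)-dicarboxylate, cis-fused (ring C2–C16–C22–C5–C6–C7) | C=C[C@@]12CC(=O)CC[C@]1(C(=O)OC)c3ccccc3N2C(=O)OC | intermediate
12 | 3-phenyl-2-(phenylsulfonyl)oxaziridine (Davis reagent) | O=S(=O)(c1ccccc1)N1OC1c1ccccc1 | starting material
13 | sodium enolate of 11 towards C5 | C=C[C@@]12CC(O[Na])=CC[C@]1(C(=O)OC)c3ccccc3N2C(=O)OC | intermediate
14 | dimethyl (4aS,9aS)-3-hydroxy-2-oxo-9a-vinyl-1,2,3,4-tetrahydro-4aH-carbazole-4a,9(9aH)-dicarboxylate, both C3 epimers | C=C[C@@]12CC(=O)C(O)C[C@]1(C(=O)OC)c3ccccc3N2C(=O)OC | intermediate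
15 | methanol | CO | starting material
16 | trimethyl orthoformate | COC(OC)OC | starting material
17 | dimethyl (2S,3S)-2-(2-methoxy-2-oxoethyl)-3-(2-oxoethyl)-2-vinylindoline-1,3-dicarboxylate | C=C[C@]1(CC(=O)OC)N(C(=O)OC)c2ccccc2[C@@]1(C(=O)OC)CC=O | intermediate
18 | dimethyl (2S,3S)-3-(2,2-dimethoxyethyl)-2-(2-methoxy-2-oxoethyl)-2-vinylindoline-1,3-dicarboxylate | C=C[C@]1(CC(=O)OC)N(C(=O)OC)c2ccccc2[C@@]1(C(=O)OC)CC(OC)OC | intermediate
19 | cis-3-hydroxy-L-proline, (2S,3R) | OC(=O)[C@H]1NCC[C@H]1O | starting material
20 | di-tert-butyl dicarbonate | CC(C)(C)OC(=O)OC(=O)OC(C)(C)C | starting material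
21 | (2S,3R)-1-(tert-butoxycarbonyl)-3-hydroxypyrrolidine-2-carboxylic acid | OC(=O)[C@H]1N(C(=O)OC(C)(C)C)CC[C@H]1O | intermediate
22 | pivalaldehyde | CC(C)(C)C=O | starting material
23 | trimethylsilyl (2S,3R)-1-(tert-butoxycarbonyl)-3-(trimethylsilyloxy)pyrrolidine-2-carboxylate | C[Si](C)(C)OC(=O)[C@H]1N(C(=O)OC(C)(C)C)CC[C@H]1O[Si](C)(C)C | intermediate
24 | tert-butyl 2-tert-butyl-4-oxohexahydro-[1,3]dioxino[5,4-b]pyrrole-5-carboxylate, cis-fused pivalaldehyde acetal of 21, acetal H cis to both ring-fusion H | O=C1O[C@H](C(C)(C)C)O[C@@H]2CCN(C(=O)OC(C)(C)C)[C@H]12 | intermediate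
25 | formaldehyde (monomer, from paraformaldehyde) | C=O | starting material
26 | lithium enolate of 24 | [Li]OC1=C2N(C(=O)OC(C)(C)C)CC[C@H]2O[C@@H](C(C)(C)C)O1 | intermediate
27 | 4a-(hydroxymethyl) derivative of 24, CH2OH trans to the ring oxygen on C15 | O=C1O[C@H](C(C)(C)C)O[C@@H]2CCN(C(=O)OC(C)(C)C)[C@]12CO | intermediate
28 | 4a-formyl derivative of 24 | O=C1O[C@H](C(C)(C)C)O[C@@H]2CCN(C(=O)OC(C)(C)C)[C@]12C=O | intermediate
29 | methyltriphenylphosphonium bromide | C[P+](c1ccccc1)(c1ccccc1)c1ccccc1.[Br-] | starting material
30 | 4a-vinyl derivative of 24 | O=C1O[C@H](C(C)(C)C)O[C@@H]2CCN(C(=O)OC(C)(C)C)[C@]12C=C | intermediate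
31 | 1-tert-butyl 2-methyl (2S,3R)-3-hydroxy-2-vinylpyrrolidine-1,2-dicarboxylate | COC(=O)[C@@]1(C=C)N(C(=O)OC(C)(C)C)CC[C@H]1O | intermediate
32 | triethylsilyl trifluoromethanesulfonate | CC[Si](CC)(CC)OS(=O)(=O)C(F)(F)F | starting material
33 | 1-tert-butyl 2-methyl (2S,3R)-3-(triethylsilyloxy)-2-vinylpyrrolidine-1,2-dicarboxylate | COC(=O)[C@@]1(C=C)N(C(=O)OC(C)(C)C)CC[C@H]1O[Si](CC)(CC)CC | intermediate
34 | tert-butyl (2S,3R)-2-formyl-3-(triethylsilyloxy)-2-vinylpyrrolidine-1-carboxylate | O=C[C@@]1(C=C)N(C(=O)OC(C)(C)C)CC[C@H]1O[Si](CC)(CC)CC | intermediate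
35 | lithium ester enolate of 18 (at C16) | C=C[C@]1(C=C(OC)O[Li])N(C(=O)OC)c2ccccc2[C@@]1(C(=O)OC)CC(OC)OC | intermediate
36 | aldol adduct: C16 (CO2Me) of the indoline half bonded to the C17 carbinol of the pyrrolidine half; bis-vinyl 1,7-diene; C2, C7, C15, C20 as in the target; mixture at C16 and C17 | COC(=O)C(C(O)[C@@]1(C=C)N(C(=O)OC(C)(C)C)CC[C@H]1O[Si](CC)(CC)CC)[C@@]2(C=C)N(C(=O)OC)c3ccccc3[C@@]2(C(=O)OC)CC(OC)OC | intermediate
37 | cyclohexene with both spiro rings: C18=C19, C17–OH, C16–CO2Me; N4-Boc, O15-TES, C5 dimethyl acetal; mixture at C16 and C17 | COC(=O)C1C(O)[C@@]2(C=C[C@@]13N(C(=O)OC)c1ccccc1[C@@]3(C(=O)OC)CC(OC)OC)N(C(=O)OC(C)(C)C)CC[C@H]2O[Si](CC)(CC)CC | intermediate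
38 | C17 methanesulfonate of 37 | COC(=O)C1C(OS(C)(=O)=O)[C@@]2(C=C[C@@]13N(C(=O)OC)c1ccccc1[C@@]3(C(=O)OC)CC(OC)OC)N(C(=O)OC(C)(C)C)CC[C@H]2O[Si](CC)(CC)CC | intermediate
39 | cyclohexa-1,4-diene ester: C16=C17 (ester on C16) and C18=C19; N4-Boc, O15-TES, C5 dimethyl acetal | COC(=O)C1=C[C@@]2(C=C[C@@]13N(C(=O)OC)c1ccccc1[C@@]3(C(=O)OC)CC(OC)OC)N(C(=O)OC(C)(C)C)CC[C@H]2O[Si](CC)(CC)CC | intermediate
40 | amino aldehyde: 39 without Boc, TES and acetal (N4–H, C15–OH, C5 aldehyde) | COC(=O)C1=C[C@@]2(C=C[C@@]13N(C(=O)OC)c1ccccc1[C@@]3(C(=O)OC)CC=O)NCC[C@H]2O | intermediate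
41 | bridged iminium ion (N4=C5) | COC(=O)C1=C[C@@]23C=C[C@@]14N(C(=O)OC)c1ccccc1[C@@]4(C(=O)OC)CC=[N+]2CC[C@H]3O | intermediate
42 | bridged diene: 16,17,18,19-tetradehydro target | COC(=O)C1=C[C@@]23C=C[C@@]14N(C(=O)OC)c1ccccc1[C@@]4(C(=O)OC)CCN2CC[C@H]3O | intermediate
43 | CNP0144467.2 | COC(=O)[C@@H]1C[C@@]23CC[C@@]14N(C(=O)OC)c1ccccc1[C@@]4(C(=O)OC)CCN2CC[C@H]3O | target

Total step count: 20 (7 for the indoline half, 8 for the pyrrolidine half, 5 from the union on).
Longest linear sequence: 13 steps (steps 8–20, from cis-3-hydroxy-L-proline).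

Steps most likely to fail

Step 16. The doubly neopentyl C–C bond may form slowly, and in the meantime the ester enolate may expel the N1 carbamate nitrogen (β-elimination with opening of the indoline) or the aldolate may revert on warming. Fallback, a Mukaiyama aldol that never exposes a free enolate to the aldehyde: from 18, silylation under internal quench (LiN(i-Pr)2 added to 18 and TMSCl in THF at −78 °C) should give the silyl ketene acetal F1; F1 and 34 are then combined with MgBr2·OEt2 in CH2Cl2 at −78 °C, and aqueous work-up removes the silyl group, so the route is rejoined at 36.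

Step 19. Closure of the bridging eight-membered iminium ion may be slower than direct reduction of the C5 aldehyde or than intermolecular condensation. Fallback, N-alkylation in place of reductive amination: from 39 the same aqueous CF3CO2H treatment followed by NaBH4 in MeOH at 0 °C should give the amino diol F2; PPh3, I2 and imidazole convert its unhindered primary alcohol into the primary iodide F3, which N4 displaces intramolecularly (SN2) on warming with K2CO3 in MeCN at high dilution, returning to the route at 42.

Step 20. The enoate flanked by two quaternary carbons may resist saturation, or hydrogen may be delivered to the bridge-shielded face so that control of C16 is lost. Fallback, stepwise reduction with C16 set by protonation: from 42, diimide (from 2-nitrobenzenesulfonylhydrazide and Et3N) should saturate only the unconjugated C18=C19 bond to give the enoate F4; Mg in MeOH then reduces the enoate by electron transfer and C16 is set by protonation of the magnesium enolate on its open face, the centre remaining adjustable by NaOMe/MeOH equilibration, and the route is rejoined at 43.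

Further compounds
F1 | step 16 | methyl trimethylsilyl ketene acetal of 18 (at C16) | C=C[C@]1(C=C(OC)O[Si](C)(C)C)N(C(=O)OC)c2ccccc2[C@@]1(C(=O)OC)CC(OC)OC
F2 | step 19 | amino diol (N4–H, C5–OH, C15–OH; ring diene intact) | COC(=O)C1=C[C@@]2(C=C[C@@]13N(C(=O)OC)c1ccccc1[C@@]3(C(=O)OC)CCO)NCC[C@H]2O
F3 | step 19 | primary iodide at C5 (N4–H, C15–OH) | COC(=O)C1=C[C@@]2(C=C[C@@]13N(C(=O)OC)c1ccccc1[C@@]3(C(=O)OC)CCI)NCC[C@H]2O
F4 | step 20 | 16,17-didehydro target (C18–C19 saturated) | COC(=O)C1=C[C@@]23CC[C@@]14N(C(=O)OC)c1ccccc1[C@@]4(C(=O)OC)CCN2CC[C@H]3O
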